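**Retrosynthetic overview**

- Ring A is a hexasubstituted benzene, counted here from the chain-bearing carbon as positions 1 to 6 (1 ten-carbon chain, 2 OH, 3 3-hydroxybenzoyl, 4 OH, 5 (E)-3-methylbut-1-enyl, 6 OMe). Positions 4, 5, 6, 1 and 2 with their oxygens are C2–C6 of a 3,5-disubstituted 4-methoxy-2-pyrone, and position 3 is the CH2 of its 6-phenacyl group. The last step opens the pyrone with methoxide and closes the bond between positions 3 and 4 by Claisen condensation.
- Phenacyl pyrone 19 comes from lateral aroylation of 6-methylpyrone 15 with silyl-protected methyl 3-hydroxybenzoate 17; 15 comes from Suzuki coupling of 3-bromopyrone 12 with (E)-alkenylboronate 14.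
- The pyrone ring comes from DBU lactonisation of 3,5-diketo ester 9, made by γ-acetylation of β-keto ester 8, itself from Roskamp homologation of aldehyde 7.
- The chain and its stereocentre come from (R)-limonene by ring ozonolysis, ketone methylenation and one-carbon homologation; the former aldehyde carbon becomes pyrone C5 and then position 1 of ring A.
- Ring order: pyrone (step 6), then ring A from the pyrone (step 14); the 3-hydroxyphenyl ring is bought.

Key step: step 14

Remark on the chemistry: bought reagents that only deliver small groups are given with SMILES in the steps and are not numbered; lithium and magnesium salts of numbered compounds are not numbered separately.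

**Route**

Step 1
Reactants: 1 (R)-limonene
Product: 3 (5R)-7,7-dimethoxy-5-(prop-1-en-2-yl)heptan-2-one, via keto aldehyde 2 (not isolated)
Conditions: O3 (1.0 equiv, Sudan Red 7B end-point), CH2Cl2/MeOH 4:1, −78 °C; Me2S, −78 °C to rt; then p-TsOH·H2O (cat.), rt; NaHCO3 work-up
Reagents that add atoms: ozone, [O-][O+]=O; methanol, CO
Why: Ozone, an electrophile, cleaves the more electron-rich trisubstituted ring alkene ahead of the 1,1-disubstituted isopropenyl group (selective ozonolysis, reductive Me2S work-up), and acid-catalysed acetalisation in methanol then takes the aldehyde of 2 but not the methyl ketone; the stereocentre is that of limonene and no bond to it is touched.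

Step 2
Reactants: 3 (5R)-7,7-dimethoxy-5-(prop-1-en-2-yl)heptan-2-one
Product: 5 (3R)-6-methyl-3-(prop-1-en-2-yl)hept-6-enal, via diene acetal 4 (not isolated)
Conditions: Ph3PCH3Br, KOtBu, THF, 0 °C to rt; then 1 M aq. HCl, THF, rt
Reagents that add atoms: methyltriphenylphosphonium bromide, C[P+](c1ccccc1)(c1ccccc1)c1ccccc1.[Br-]; water, O
Why: Wittig methylenation converts the only free carbonyl, the methyl ketone, into the 2-methylprop-2-enyl terminus while the aldehyde is masked, and dilute aqueous acid then hydrolyses the dimethyl acetal without protonating the two 1,1-disubstituted alkenes.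

Step 3
Reactants: 5 (3R)-6-methyl-3-(prop-1-en-2-yl)hept-6-enal
Product: 7 (4R)-7-methyl-4-(prop-1-en-2-yl)oct-7-enal, via methyl enol ether 6 (not isolated)
Conditions: Ph3P(CH2OMe)Cl, KOtBu, THF, 0 °C; then 2 M aq. HCl, THF, 0 °C to rt
Reagents that add atoms: (methoxymethyl)triphenylphosphonium chloride, COC[P+](c1ccccc1)(c1ccccc1)c1ccccc1.[Cl-]; water, O
Why: Wittig methoxymethylenation and hydrolysis of the resulting enol ether is the standard one-carbon homologation of an aldehyde; the former aldehyde carbon becomes the CH2 that will be pyrone C5.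

Step 4
Reactants: 7 (4R)-7-methyl-4-(prop-1-en-2-yl)oct-7-enal
Product: 8 ethyl (6R)-9-methyl-3-oxo-6-(prop-1-en-2-yl)dec-9-enoate
Conditions: N2CHCO2Et (1.2 equiv), SnCl2 (10 mol%), CH2Cl2, rt
Reagents that add atoms: ethyl diazoacetate, [N-]=[N+]=CC(=O)OCC
Why: Roskamp reaction: SnCl2-catalysed addition of ethyl diazoacetate to the aldehyde with 1,2-hydride shift and loss of N2 gives the β-keto ester directly, and SnCl2, a weak Lewis acid used in catalytic amount at rt, is not expected to trigger carbonyl–ene closure onto the isopropenyl group.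

Step 5
Reactants: 8 ethyl (6R)-9-methyl-3-oxo-6-(prop-1-en-2-yl)dec-9-enoate
Product: 9 ethyl 4-[(2R)-5-methyl-2-(prop-1-en-2-yl)hex-5-enyl]-3,5-dioxohexanoate (epimers at C4, enol tautomers)
Conditions: LiN(iPr)2 (2.3 equiv), THF, −78 to 0 °C; MeC(O)N(OMe)Me (1.2 equiv), −78 to 0 °C; aq. HCl quench
Reagents that add atoms: N-methoxy-N-methylacetamide, CC(=O)N(C)OC
Why: The 1,3-dianion of the β-keto ester reacts at its more basic γ-carbon (Claisen-type γ-acylation), and the chelated tetrahedral adduct of the Weinreb amide holds until quench, so that neither over-addition nor proton transfer from the product occurs; the new CH is not a lasting stereocentre because it becomes sp2 in step 6.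

Step 6
Reactants: 9 ethyl 4-[(2R)-5-methyl-2-(prop-1-en-2-yl)hex-5-enyl]-3,5-dioxohexanoate
Product: 10 4-hydroxy-6-methyl-5-[(2R)-5-methyl-2-(prop-1-en-2-yl)hex-5-enyl]pyran-2-one
Conditions: DBU (1.5 equiv), toluene, 100 °C; cold dilute aq. HCl wash
Reagents that add atoms: none
Why: DBU enolises the 3,5-diketo ester and the C5 enol oxygen closes onto the ester (lactonisation by intramolecular transesterification, 6-exo-trig), the established route from 3,5-dioxo esters to 4-hydroxy-2-pyrones.

Step 7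
Reactants: 10 4-hydroxy-6-methyl-5-[(2R)-5-methyl-2-(prop-1-en-2-yl)hex-5-enyl]pyran-2-one
Product: 11 3-bromo-4-hydroxy-6-methyl-5-[(2R)-5-methyl-2-(prop-1-en-2-yl)hex-5-enyl]pyran-2-one
Conditions: NBS (1.0 equiv), CH2Cl2, −20 to 0 °C, dark
Reagents that add atoms: N-bromosuccinimide, O=C1CCC(=O)N1Br
Why: C3 of the 4-hydroxy-2-pyrone is the α-carbon of a vinylogous acid enol and undergoes electrophilic bromination far faster than the two isolated alkenes, so one equivalent of NBS at low temperature in the dark should be chemoselective.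

Step 8
Reactants: 11 3-bromo-4-hydroxy-6-methyl-5-[(2R)-5-methyl-2-(prop-1-en-2-yl)hex-5-enyl]pyran-2-one
Product: 12 3-bromo-4-methoxy-6-methyl-5-[(2R)-5-methyl-2-(prop-1-en-2-yl)hex-5-enyl]pyran-2-one
Conditions: Me2SO4 (1.2 equiv), K2CO3 (1.5 equiv), acetone, 50 °C
Reagents that add atoms: dimethyl sulfate, COS(=O)(=O)OC
Why: Williamson-type O-methylation of the pyrone potassium salt with Me2SO4 in acetone is the classical entry to 4-methoxy-2-pyrones, the conjugated 2-pyrone being favoured over the 2-methoxy-4-pyranone isomer.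

Step 9
Reactants: 13 3-methylbut-1-yne
Product: 14 (E)-4,4,5,5-tetramethyl-2-(3-methylbut-1-enyl)-1,3,2-dioxaborolane
Conditions: HBpin (1.1 equiv), Cp2Zr(H)Cl (5 mol%), Et3N (10 mol%), neat, 40 °C, sealed tube
Reagents that add atoms: pinacolborane, B1OC(C)(C)C(C)(C)O1
Why: Cp2Zr(H)Cl-catalysed hydroboration adds H–B syn and anti-Markovnikov across the terminal alkyne, which sets the E geometry of the future butenyl side chain at position 5 of ring A.

Step 10
Reactants: 12 3-bromo-4-methoxy-6-methyl-5-[(2R)-5-methyl-2-(prop-1-en-2-yl)hex-5-enyl]pyran-2-one; 14 (E)-4,4,5,5-tetramethyl-2-(3-methylbut-1-enyl)-1,3,2-dioxaborolane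
Product: 15 4-methoxy-6-methyl-3-[(E)-3-methylbut-1-enyl]-5-[(2R)-5-methyl-2-(prop-1-en-2-yl)hex-5-enyl]pyran-2-one
Conditions: Pd(dppf)Cl2 (5 mol%), K3PO4 (3 equiv), 1,4-dioxane/H2O 10:1, 70 °C
Reagents that add atoms: none
Why: Suzuki–Miyaura coupling of the C3 bromide, whose C–Br bond is activated by the lactone carbonyl for oxidative addition to zerovalent palladium, with the alkenylboronate proceeds with retention of the E geometry, and the mild phosphate base spares the lactone.

Step 11
Reactants: 16 methyl 3-hydroxybenzoate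
Product: 17 methyl 3-(tert-butyldimethylsilyloxy)benzoate
Conditions: TBSCl, imidazole, DMF, rt
Reagents that add atoms: tert-butyldimethylsilyl chloride, CC(C)(C)[Si](C)(C)Cl
Why: Standard silylation masks the acidic phenol so that the ester can serve as acyl donor in step 12.

Step 12
Reactants: 15 4-methoxy-6-methyl-3-[(E)-3-methylbut-1-enyl]-5-[(2R)-5-methyl-2-(prop-1-en-2-yl)hex-5-enyl]pyran-2-one; 17 methyl 3-(tert-butyldimethylsilyloxy)benzoate
Product: 18 6-[2-[3-(tert-butyldimethylsilyloxy)phenyl]-2-oxoethyl]-4-methoxy-3-[(E)-3-methylbut-1-enyl]-5-[(2R)-5-methyl-2-(prop-1-en-2-yl)hex-5-enyl]pyran-2-one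
Conditions: LiN(iPr)2 (2.2 equiv), THF, −78 °C; 17 (1.1 equiv), −78 to −30 °C; AcOH quench
Reagents that add atoms: none
Why: The 6-methyl group is the only position whose anion is conjugated through both ring double bonds to the lactone carbonyl (C3 is blocked), so lateral lithiation followed by Claisen-type C-acylation with the ester gives the 6-phenacyl pyrone, the second equivalent of base absorbing the more acidic product.

Step 13
Reactants: 18 6-[2-[3-(tert-butyldimethylsilyloxy)phenyl]-2-oxoethyl]-4-methoxy-3-[(E)-3-methylbut-1-enyl]-5-[(2R)-5-methyl-2-(prop-1-en-2-yl)hex-5-enyl]pyran-2-one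
Product: 19 6-[2-(3-hydroxyphenyl)-2-oxoethyl]-4-methoxy-3-[(E)-3-methylbut-1-enyl]-5-[(2R)-5-methyl-2-(prop-1-en-2-yl)hex-5-enyl]pyran-2-one
Conditions: Bu4NF (1.1 equiv), AcOH (1.1 equiv), THF, 0 °C
Reagents that add atoms: none
Why: Fluoride cleaves the aryl silyl ether, and acetic acid buffering keeps the acidic phenacyl pyrone from being opened by basic fluoride.

Step 14
Reactants: 19 6-[2-(3-hydroxyphenyl)-2-oxoethyl]-4-methoxy-3-[(E)-3-methylbut-1-enyl]-5-[(2R)-5-methyl-2-(prop-1-en-2-yl)hex-5-enyl]pyran-2-one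
Product: 21 CNP0208548.1, [2,6-dihydroxy-4-methoxy-3-[(2R)-5-methyl-2-(prop-1-en-2-yl)hex-5-enyl]-5-[(E)-3-methylbut-1-enyl]phenyl](3-hydroxyphenyl)methanone, via ring-opened methyl ester 20 (not isolated)
Conditions: Mg(OMe)2 (6 equiv), MeOH, reflux, argon; cold 0.5 M aq. HCl work-up
Reagents that add atoms: none
Why: Methoxide adds to the lactone carbonyl C2 and opens the pyrone to the magnesium chelate of 20, in which the retained C3=C4 enol ether geometry holds the new methyl ester cis to the C5 arm; the chelated 1,3-diketone carbanion (the phenacyl CH2, the future position 3 of ring A) then attacks the ester carbon (the future position 4), methoxide leaves and two enolisations aromatise ring A. The closest known reaction type is the Mg(OMe)2-mediated recyclisation of 6-(2-oxoalkyl)-4-hydroxy- and 4-methoxy-2-pyrones to acylphloroglucinols, an intramolecular Claisen (Dieckmann-type) condensation that copies polyketide folding. Ring A closes in the 6-exo-trig mode at the ester carbonyl. No stereocentre is formed, and the chain stereocentre is not acidic and is kept. The step needs C-acylation by the diketone carbon instead of retro-Claisen cleavage or closure through oxygen: the magnesium chelate keeps the diketone as an enolate that resists cleavage, the blocked C3 and the fixed enol ether leave no aldol path, and exchange of the C4 methoxy group by methoxide is degenerate.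

**Compound list**

1 | (R)-limonene, (4R)-1-methyl-4-(prop-1-en-2-yl)cyclohexene | CC1=CC[C@@H](CC1)C(C)=C | starting material
2 | (3R)-6-oxo-3-(prop-1-en-2-yl)heptanal | CC(=O)CC[C@H](CC=O)C(C)=C | intermediate (not isolated)
3 | (5R)-7,7-dimethoxy-5-(prop-1-en-2-yl)heptan-2-one | CC(=O)CC[C@H](CC(OC)OC)C(C)=C | intermediate
4 | (5R)-7,7-dimethoxy-2-methyl-5-(prop-1-en-2-yl)hept-1-ene | C=C(C)CC[C@H](CC(OC)OC)C(C)=C | intermediate (not isolated)
5 | (3R)-6-methyl-3-(prop-1-en-2-yl)hept-6-enal | C=C(C)CC[C@H](CC=O)C(C)=C | intermediate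
6 | (4R)-1-methoxy-7-methyl-4-(prop-1-en-2-yl)octa-1,7-diene (E/Z mixture) | C=C(C)CC[C@H](CC=COC)C(C)=C | intermediate (not isolated)
7 | (4R)-7-methyl-4-(prop-1-en-2-yl)oct-7-enal | C=C(C)CC[C@H](CCC=O)C(C)=C | intermediate
8 | ethyl (6R)-9-methyl-3-oxo-6-(prop-1-en-2-yl)dec-9-enoate | C=C(C)CC[C@H](CCC(=O)CC(=O)OCC)C(C)=C | intermediate
9 | ethyl 4-[(2R)-5-methyl-2-(prop-1-en-2-yl)hex-5-enyl]-3,5-dioxohexanoate | C=C(C)CC[C@H](CC(C(C)=O)C(=O)CC(=O)OCC)C(C)=C | intermediate
10 | 4-hydroxy-6-methyl-5-[(2R)-5-methyl-2-(prop-1-en-2-yl)hex-5-enyl]pyran-2-one | C=C(C)CC[C@H](CC1=C(C)OC(=O)C=C1O)C(C)=C | intermediate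
11 | 3-bromo-4-hydroxy-6-methyl-5-[(2R)-5-methyl-2-(prop-1-en-2-yl)hex-5-enyl]pyran-2-one | C=C(C)CC[C@H](CC1=C(C)OC(=O)C(Br)=C1O)C(C)=C | intermediate
12 | 3-bromo-4-methoxy-6-methyl-5-[(2R)-5-methyl-2-(prop-1-en-2-yl)hex-5-enyl]pyran-2-one | C=C(C)CC[C@H](CC1=C(C)OC(=O)C(Br)=C1OC)C(C)=C | intermediate
13 | 3-methylbut-1-yne | CC(C)C#C | starting material
14 | (E)-4,4,5,5-tetramethyl-2-(3-methylbut-1-enyl)-1,3,2-dioxaborolane | CC(C)/C=C/B1OC(C)(C)C(C)(C)O1 | intermediate
15 | 4-methoxy-6-methyl-3-[(E)-3-methylbut-1-enyl]-5-[(2R)-5-methyl-2-(prop-1-en-2-yl)hex-5-enyl]pyran-2-one | C=C(C)CC[C@H](CC1=C(C)OC(=O)C(/C=C/C(C)C)=C1OC)C(C)=C | intermediate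
16 | methyl 3-hydroxybenzoate | COC(=O)c1cccc(O)c1 | starting material
17 | methyl 3-(tert-butyldimethylsilyloxy)benzoate | COC(=O)c1cccc(O[Si](C)(C)C(C)(C)C)c1 | intermediate
18 | 6-[2-[3-(tert-butyldimethylsilyloxy)phenyl]-2-oxoethyl]-4-methoxy-3-[(E)-3-methylbut-1-enyl]-5-[(2R)-5-methyl-2-(prop-1-en-2-yl)hex-5-enyl]pyran-2-one | C=C(C)CC[C@H](CC1=C(CC(=O)c2cccc(O[Si](C)(C)C(C)(C)C)c2)OC(=O)C(/C=C/C(C)C)=C1OC)C(C)=C | intermediate
19 | 6-[2-(3-hydroxyphenyl)-2-oxoethyl]-4-methoxy-3-[(E)-3-methylbut-1-enyl]-5-[(2R)-5-methyl-2-(prop-1-en-2-yl)hex-5-enyl]pyran-2-one | C=C(C)CC[C@H](CC1=C(CC(=O)c2cccc(O)c2)OC(=O)C(/C=C/C(C)C)=C1OC)C(C)=C | intermediate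
20 | methyl (2E)-7-(3-hydroxyphenyl)-3-methoxy-2-[(E)-3-methylbut-1-enyl]-4-[(2R)-5-methyl-2-(prop-1-en-2-yl)hex-5-enyl]-5,7-dioxohept-2-enoate (C4 epimers, as magnesium chelate in the flask) | COC(=O)/C(/C=C/C(C)C)=C(/OC)C(C[C@@H](CCC(C)=C)C(C)=C)C(=O)CC(=O)c1cccc(O)c1 | intermediate (not isolated)
21 | CNP0208548.1, [2,6-dihydroxy-4-methoxy-3-[(2R)-5-methyl-2-(prop-1-en-2-yl)hex-5-enyl]-5-[(E)-3-methylbut-1-enyl]phenyl](3-hydroxyphenyl)methanone | C=C(C)CC[C@H](Cc1c(O)c(C(=O)c2cccc(O)c2)c(O)c(/C=C/C(C)C)c1OC)C(=C)C | target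

**Step count**

Total step count: 14. Longest linear sequence: 12 steps (steps 1–8, 10, 12, 13, 14).

**Steps most likely to fail**

1. Step 14. The crowded, fully substituted lactone may open too slowly, so that methoxide instead cleaves the 1,3-diketone by retro-Claisen scission, or the opened chain may close through the enol oxygen instead of through carbon. The fallback sets out from 11 and comes back at 21; it moves the recyclisation to the 4-hydroxy pyrone series and sets the methyl ether afterwards. Mitsunobu etherification of 11 with 2-(trimethylsilyl)ethanol (PPh3, diisopropyl azodicarboxylate) should give 3-bromo-6-methyl-5-[(2R)-5-methyl-2-(prop-1-en-2-yl)hex-5-enyl]-4-[2-(trimethylsilyl)ethoxy]pyran-2-one F1. Suzuki coupling with 14 as in step 10 should give 6-methyl-3-[(E)-3-methylbut-1-enyl]-5-[(2R)-5-methyl-2-(prop-1-en-2-yl)hex-5-enyl]-4-[2-(trimethylsilyl)ethoxy]pyran-2-one F2. Lateral aroylation with 17 as in step 12 should give 6-[2-[3-(tert-butyldimethylsilyloxy)phenyl]-2-oxoethyl]-3-[(E)-3-methylbut-1-enyl]-5-[(2R)-5-methyl-2-(prop-1-en-2-yl)hex-5-enyl]-4-[2-(trimethylsilyl)ethoxy]pyran-2-one F3. Bu4NF then removes both silicon groups to give 4-hydroxy-6-[2-(3-hydroxyphenyl)-2-oxoethyl]-3-[(E)-3-methylbut-1-enyl]-5-[(2R)-5-methyl-2-(prop-1-en-2-yl)hex-5-enyl]pyran-2-one F4. Mg(OMe)2 in refluxing methanol should convert this into (3-hydroxyphenyl)[2,4,6-trihydroxy-3-[(E)-3-methylbut-1-enyl]-5-[(2R)-5-methyl-2-(prop-1-en-2-yl)hex-5-enyl]phenyl]methanone F5. One equivalent of Me2SO4 with K2CO3 in acetone should then methylate the most acidic hydroxyl, the one para to the ketone and the only ring A hydroxyl not hydrogen-bonded to it, ahead of the less acidic phenol of the other ring, to give 21.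

2. Step 12. After lateral deprotonation of the crowded pyrone, acyl transfer from the methyl ester may be slow, so that the lithiated pyrone decays or is quenched by proton transfer from the product. The fallback sets out from 15 and comes back at 18. Aldol addition of lithiated 15 (LiN(iPr)2, THF, −78 °C) to bought 3-(tert-butyldimethylsilyloxy)benzaldehyde should give 6-[2-[3-(tert-butyldimethylsilyloxy)phenyl]-2-hydroxyethyl]-4-methoxy-3-[(E)-3-methylbut-1-enyl]-5-[(2R)-5-methyl-2-(prop-1-en-2-yl)hex-5-enyl]pyran-2-one F6 as a mixture of carbinol epimers. Oxidation with Dess–Martin periodinane (CH2Cl2, NaHCO3) should give ketone 18.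

3. Step 8. Because the 4-oxygen is flanked by bromine and the C5 chain, alkylation may drift to the lactone carbonyl oxygen and give the 2-methoxy-4-pyranone isomer. The fallback sets out from 10 and comes back at 12 by reversing the order of the two steps. Me2SO4/K2CO3 in acetone should methylate the less hindered, 3-unsubstituted pyrone 10 to 4-methoxy-6-methyl-5-[(2R)-5-methyl-2-(prop-1-en-2-yl)hex-5-enyl]pyran-2-one F7. Bromination at C3 with NBS in MeCN at 0 °C in the dark should then give 12.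

Further compounds
F1 | step 14 | 3-bromo-6-methyl-5-[(2R)-5-methyl-2-(prop-1-en-2-yl)hex-5-enyl]-4-[2-(trimethylsilyl)ethoxy]pyran-2-one | C=C(C)CC[C@H](CC1=C(C)OC(=O)C(Br)=C1OCC[Si](C)(C)C)C(C)=C
F2 | step 14 | 6-methyl-3-[(E)-3-methylbut-1-enyl]-5-[(2R)-5-methyl-2-(prop-1-en-2-yl)hex-5-enyl]-4-[2-(trimethylsilyl)ethoxy]pyran-2-one | C=C(C)CC[C@H](CC1=C(C)OC(=O)C(/C=C/C(C)C)=C1OCC[Si](C)(C)C)C(C)=C
F3 | step 14 | 6-[2-[3-(tert-butyldimethylsilyloxy)phenyl]-2-oxoethyl]-3-[(E)-3-methylbut-1-enyl]-5-[(2R)-5-methyl-2-(prop-1-en-2-yl)hex-5-enyl]-4-[2-(trimethylsilyl)ethoxy]pyran-2-one | C=C(C)CC[C@H](CC1=C(CC(=O)c2cccc(O[Si](C)(C)C(C)(C)C)c2)OC(=O)C(/C=C/C(C)C)=C1OCC[Si](C)(C)C)C(C)=C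
F4 | step 14 | 4-hydroxy-6-[2-(3-hydroxyphenyl)-2-oxoethyl]-3-[(E)-3-methylbut-1-enyl]-5-[(2R)-5-methyl-2-(prop-1-en-2-yl)hex-5-enyl]pyran-2-one | C=C(C)CC[C@H](CC1=C(CC(=O)c2cccc(O)c2)OC(=O)C(/C=C/C(C)C)=C1O)C(C)=C
F5 | step 14 | (3-hydroxyphenyl)[2,4,6-trihydroxy-3-[(E)-3-methylbut-1-enyl]-5-[(2R)-5-methyl-2-(prop-1-en-2-yl)hex-5-enyl]phenyl]methanone | C=C(C)CC[C@H](Cc1c(O)c(C(=O)c2cccc(O)c2)c(O)c(/C=C/C(C)C)c1O)C(C)=C
F6 | step 12 | 6-[2-[3-(tert-butyldimethylsilyloxy)phenyl]-2-hydroxyethyl]-4-methoxy-3-[(E)-3-methylbut-1-enyl]-5-[(2R)-5-methyl-2-(prop-1-en-2-yl)hex-5-enyl]pyran-2-one | C=C(C)CC[C@H](CC1=C(CC(O)c2cccc(O[Si](C)(C)C(C)(C)C)c2)OC(=O)C(/C=C/C(C)C)=C1OC)C(C)=C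
F7 | step 8 | 4-methoxy-6-methyl-5-[(2R)-5-methyl-2-(prop-1-en-2-yl)hex-5-enyl]pyran-2-one | C=C(C)CC[C@H](CC1=C(C)OC(=O)C=C1OC)C(C)=C
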